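A fixed rate constant cannot be what takes Z in the spring run: the first 6.00 h cost 4 percentage points of the Z charged and the next 4.00 h cost 4.6 points, a faster loss with less Z present. Something is growing in the first phase, and two of us dispute what it is.

| setting | spring | flask |
|---|---|---|
| Z | 1 M | 0.50 M |
| L | 0.90 M | 0.900 M |
| remark | run made earlier |  |
| time |  | 30 h |
| volume of the second phase over the first |  | 0.50 |

spring run (percent of the Z charged)

| time / h | J / % | Z / % |
|---|---|---|
| 0.833 | 0 | 99.7 |
| 2.50 | 0.9 | 98.9 |
| 4.00 | 1.6 | 97.9 |
| 6.00 | 2.4 | 96.0 |
| 10.0 | 6.6 | 91.4 |

(scatter of a reading: 0.3 percentage points)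

- in the second phase: L; everything else is in the first
- charges count per volume of the first phase; a concentration in a rate is the amount of a species over the volume of its own phase; every rate counts per litre of the first phase
- the earlier runs hold the two phases in the same ratio of volumes as the flask asked about

- J at 30 h, in percent of the Z charged
- part of the Z charged that has reacted at 30 h

The forecast holds that the product speeds its own making, so that in the new flask, with less Z charged, “the product concentration driving the acceleration is also halved”. It stands at 26% of Z reacted (range 17% to 45%) and 20% of J (range 11% to 35%).

I hold that a reagent is crossing from L in the second phase. Then c(Z) falls pseudo-first-order at each moment, and to a first reckoning what has crossed by a given hour is the same in both flasks, since L and the phase ratio match. Early on, in this view, the crossed reagent grows in step with the hours, so the fractional loss rate of Z does too, and the logarithm of charged over remaining Z grows with the square of the time. From the last spring reading, a loss of 8.6 points against a scatter of 0.3 points, I read 33.3 h for the squared-time clock of Z, the hour at which that logarithm would reach one.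

Round one: the logarithm at 30 h is that time over 33.3 h, squared, 0.809, so the flask reacts 55.5%. Round two: if each Z takes one L, that answer leaves 69.2% of the L charge. Scaling the logarithm by this share gives 42.9%, which is my number, more than the forecast's 26%. For J I offer no figure.

The flask gives 37.2% of Z reacted and 18.8% of J at 30 h.

    X → Q (k = 3.85 × 10⁻⁴ min⁻¹)
    Z + X → J (k = 0.00143 M⁻¹ min⁻¹)
    J ⇌ D (K = 0.753, k = 0.00112 min⁻¹)
    X → E (k = 2.31 × 10⁻⁷ min⁻¹)
    X + J → G (k = 0.00210 M⁻¹ min⁻¹)
    X ⇌ L, rate k6*([X] - [L]/K6) per volume of the first phase (partition coefficient = 0.580, kL = 1.75 × 10⁻⁴ min⁻¹)

The forecast's J share of the reacted Z, 75 to 80%, belongs to early hours: the neighbour read at 8.00 h shows 81.7%, while this flask at 30 h shows 50.5%. Two rounds with the clock stand 5.7 points above this flask. For a neighbour charged with 0.20 M of Z, the same clock and two rounds give 50.8%, and that neighbour reads more than this flask, at 43.5%.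

All runs were generated by integration with made-up constants; scatter was added.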